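**Plan**

- Retrosynthesis (ring locants: C1 carries the butenoic acid chain, C2 is the ketone, C3 the heptenyl carbon, C4 the CH2OH carbon, C5 and C6 the carbinols): C1–C2 and C5–C6 are cut together in one [4+2] step, after the C3–alkenyl bond (Suzuki–Miyaura) and the side-chain C=C (Wittig).
- Enabling feature: C2=O and C5–OH stand 1,4 across the C3=C4 alkene, so the ring is the opened form of a 7-oxabicyclo[2.2.1]hept-2-ene, the Diels–Alder adduct of a 2-acyloxyfuran (furan O becomes the C5 hydroxyl, furan C2 the ketone). The aldehyde carbon needed for the Wittig step lies two atoms from C1 and serves, at the acid level, as the carbonyl of a three-atom tether O–C(=O)–CH2 from the furan C2 oxygen to C1.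
- Forward: butenolide (furan ring) → furan-2-yl ester of a Z-enol ether acid → intramolecular Diels–Alder reaction (carbocycle, oxygen bridge and temporary γ-lactone at once) → lactol → Wittig opening to the hydroxy enone → Suzuki–Miyaura coupling → deprotection.
- Stereochemistry: C1/C6 cis from the Z-alkene, both exo because of the short tether and therefore cis to the bridge oxygen (C5–OH); absolute configuration from the (S)-1-(2,4,6-triisopropylphenyl)ethyl group on the enol oxygen; side-chain carbinol from (R)-2-methyloxirane; E-alkenes from cross-metathesis and a stabilised ylide.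

Key step: step 8

Assumption: 1,3-dihydroxyacetone is charged as its commercial dimer, which reacts as the monomer, and (S)-1-(2,4,6-triisopropylphenyl)ethanol is taken as commercially available in enantiopure form.

**Route**

Step 1
Reactants: 1 1,3-dihydroxyacetone; 2 ethyl (triphenylphosphoranylidene)acetate
Product: 4 4-(hydroxymethyl)furan-2(5H)-one, via ethyl 4-hydroxy-3-(hydroxymethyl)but-2-enoate 3 (not isolated)
Conditions: CH2Cl2, rt
Reagents that add atoms: none
Why: Wittig olefination of the ketone gives enoate 3, in which one CH2OH group is necessarily cis to the ester and lactonises with loss of ethanol; no stereocentre arises.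

Step 2
Reactants: 4 4-(hydroxymethyl)furan-2(5H)-one
Product: 5 4-{[(tert-butyldimethylsilyl)oxy]methyl}furan-2(5H)-one
Conditions: TBSCl, imidazole, DMF, 0 °C to rt
Reagents that add atoms: tert-butyldimethylsilyl chloride, CC(C)(C)[Si](C)(C)Cl
Why: Silyl ether formation at the primary alcohol; the lactone is inert to imidazole.

Step 3
Reactants: 5 4-{[(tert-butyldimethylsilyl)oxy]methyl}furan-2(5H)-one
Product: 7 3-bromo-4-{[(tert-butyldimethylsilyl)oxy]methyl}furan-2(5H)-one, via 3,4-dibromolactone 6 (not isolated)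
Conditions: Br2, CH2Cl2, 0 °C to rt; then Et3N, 0 °C
Reagents that add atoms: bromine, BrBr
Why: Bromination–dehydrobromination: bromine adds across the lactone alkene and the amine removes HBr through the acidic C3–H (E1cB), which returns the conjugated α-bromobutenolide.

Step 4
Reactants: 8 (S)-1-(2,4,6-triisopropylphenyl)ethanol
Product: 9 (S)-2-[1-(allyloxy)ethyl]-1,3,5-triisopropylbenzene
Conditions: NaH, allyl bromide, THF/DMF, 0 °C to rt
Reagents that add atoms: allyl bromide, C=CCBr
Why: Williamson ether synthesis at oxygen; the benzylic stereocentre is not involved and stays (S).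

Step 5
Reactants: 9 (S)-2-[1-(allyloxy)ethyl]-1,3,5-triisopropylbenzene; 10 acrylic acid
Product: 11 (E)-4-[(S)-1-(2,4,6-triisopropylphenyl)ethoxy]but-2-enoic acid
Conditions: second-generation Hoveyda–Grubbs catalyst RuCl2(H2IMes)(=CH-C6H4-2-O-i-Pr) (5 mol %), CH2Cl2, 40 °C
Reagents that add atoms: none
Why: Olefin cross-metathesis of a terminal allyl ether with an acrylic partner that does not homodimerise; the conjugated product should form E under thermodynamic control.

Step 6
Reactants: 11 (E)-4-[(S)-1-(2,4,6-triisopropylphenyl)ethoxy]but-2-enoic acid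
Product: 13 (Z)-4-[(S)-1-(2,4,6-triisopropylphenyl)ethoxy]but-3-enoic acid, via dilithium dienediolate 12 (not isolated)
Conditions: LiN(i-Pr)2 (2.2 equiv), THF/DMPU, −78 °C; then AcOH, −78 °C
Reagents that add atoms: none
Why: Deconjugative protonation of an enoate: γ-deprotonation of the lithium carboxylate gives dienediolate 12 and kinetic protonation at the α-carbon leaves the double bond as the enol ether, expected Z because lithium chelation by the ether oxygen holds that oxygen cis in the dienolate.

Step 7
Reactants: 13 (Z)-4-[(S)-1-(2,4,6-triisopropylphenyl)ethoxy]but-3-enoic acid; 7 3-bromo-4-{[(tert-butyldimethylsilyl)oxy]methyl}furan-2(5H)-one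
Product: 15 3-bromo-4-{[(tert-butyldimethylsilyl)oxy]methyl}furan-2-yl (Z)-4-[(S)-1-(2,4,6-triisopropylphenyl)ethoxy]but-3-enoate, via acyl chloride 14 (not isolated)
Conditions: 13, 1-chloro-N,N,2-trimethylprop-1-en-1-amine, CH2Cl2, 0 °C; then 7, Et3N, DMAP (cat.), −40 to 0 °C
Reagents that add atoms: none
Why: Neutral acyl chloride formation followed by O-acylation of the amine-generated 2-furanolate of 7 (enol ester formation): the hard acyl electrophile should react at oxygen because this gives the aromatic furan, and the Z-enol ether and the stereocentre are not touched.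

Step 8
Reactants: 15 3-bromo-4-{[(tert-butyldimethylsilyl)oxy]methyl}furan-2-yl (Z)-4-[(S)-1-(2,4,6-triisopropylphenyl)ethoxy]but-3-enoate
Product: 16 exo cycloadduct: 7-oxabicyclo[2.2.1]hept-2-ene whose bridgehead C1 (former furan C2) carries the lactone oxygen; C2 Br; C3 CH2OTBS; C4 bridgehead H; C5 exo O-auxiliary; C6 exo CH2 that closes the γ-lactone O–C(=O)–CH2 back to C1
Conditions: PhMe (0.01 M), BHT, 140 °C, sealed tube
Reagents that add atoms: none
Why: Thermal intramolecular Diels–Alder reaction of the furan: the 2-acyloxyfuran diene adds suprafacially across the tethered Z-enol ether in one concerted, asynchronous step that joins furan C2 to C3 of the butenoate (ring C2–C1) and furan C5 to C4 of the butenoate (ring C5–C6); the closest known reaction type is the intramolecular Diels–Alder reaction of furans that carry the alkene on a three-atom tether through a C2 heteroatom, as in 2-amidofurans, together with intermolecular Diels–Alder reactions of 2-acyloxyfurans. The carbocycle closes in the [4+2] mode with the furan oxygen left as its 1,4-bridge, and the five-membered lactone closes as the ring fused at the new bridgehead C–C bond, with the tether exo. Ring C1 and C6 come out cis because the alkene is Z, and both substituents sit exo because a three-atom tether can span only the face syn to the oxygen bridge, so the C1 carbon branch, the C6 oxygen and the bridge oxygen (the later C5 hydroxyl) should end all-cis. The absolute sense should come from the (S)-auxiliary: in the s-trans enol ether with the carbinol C–H eclipsing the vinyl C–H the aryl group covers the Si face of the oxygen-bearing carbon, the furan adds to its Re face, and a minor diastereomer would be removed by chromatography. Regiochemistry is fixed by the tether and the furan is the only diene present; the step needs the cisoid ester rotamer and a forward equilibrium, which high dilution, the furan bromine (halogenated furans cyclise more readily) and the strain-free γ-lactone should provide.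

Step 9
Reactants: 16 exo cycloadduct
Product: 17 lactol: 16 with the lactone C=O reduced to CH–OH (anomeric mixture)
Conditions: i-Bu2AlH (1.1 equiv), CH2Cl2, −78 °C; aq. KNaC4H4O6 (potassium sodium tartrate)
Reagents that add atoms: none
Why: Lactone-to-lactol half-reduction: the five-membered aluminium hemiacetal is expected to persist at −78 °C, and because the C2 ketone is still masked as the bridged ketal no other carbonyl group is present; the new anomeric centre is of no consequence.

Step 10
Reactants: 18 tert-butyl 2-bromopropanoate; 19 triphenylphosphine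
Product: 21 tert-butyl 2-(triphenylphosphoranylidene)propanoate, via phosphonium bromide 20 (not isolated)
Conditions: PhMe, 80 °C; then aq. NaOH, CH2Cl2, rt
Reagents that add atoms: none
Why: SN2 quaternisation of triphenylphosphine by the α-bromo ester and deprotonation of the salt give the stabilised, storable ylide.

Step 11
Reactants: 17 lactol; 21 tert-butyl 2-(triphenylphosphoranylidene)propanoate
Product: 23 tert-butyl (E)-4-[(1R,5R,6S)-3-bromo-4-{[(tert-butyldimethylsilyl)oxy]methyl}-5-hydroxy-2-oxo-6-[(S)-1-(2,4,6-triisopropylphenyl)ethoxy]cyclohex-3-en-1-yl]-2-methylbut-2-enoate, via hydroxy keto aldehyde 22 (not isolated)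
Conditions: PhMe, 60 °C
Reagents that add atoms: none
Why: Wittig olefination of a lactol: ring–chain opening gives the aldehyde and a bridgehead hemiketal that collapses to the C2 ketone and frees the C5 hydroxyl (22), the stabilised α-methyl ylide gives the E-trisubstituted enoate and leaves the hindered enone alone, and the neutral medium should keep C1 (α to the ketone) from epimerising.

Step 12
Reactants: 24 (R)-2-methyloxirane; 25 but-3-en-1-ylmagnesium bromide
Product: 26 (R)-hept-6-en-2-ol
Conditions: CuI (10 mol %), THF, −30 to 0 °C; aq. NH4Cl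
Reagents that add atoms: none
Why: Copper-catalysed Grignard opening of the epoxide at its unsubstituted carbon (SN2), so the stereocentre is not attacked and the (R) configuration of 24 is carried into the carbinol.

Step 13
Reactants: 26 (R)-hept-6-en-2-ol
Product: 27 (R)-tert-butyl(hept-6-en-2-yloxy)dimethylsilane
Conditions: TBSCl, imidazole, DMF, rt
Reagents that add atoms: tert-butyldimethylsilyl chloride, CC(C)(C)[Si](C)(C)Cl
Why: Silyl ether formation at the secondary alcohol with retention, since only the O–H bond reacts.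

Step 14
Reactants: 27 (R)-tert-butyl(hept-6-en-2-yloxy)dimethylsilane; 28 vinylboronic acid pinacol ester
Product: 29 (R,E)-tert-butyldimethyl{[7-(4,4,5,5-tetramethyl-1,3,2-dioxaborolan-2-yl)hept-6-en-2-yl]oxy}silane
Conditions: second-generation Grubbs catalyst RuCl2(H2IMes)(PCy3)(=CHPh) (5 mol %), CH2Cl2, 40 °C
Reagents that add atoms: none
Why: Olefin cross-metathesis of a terminal alkene with the vinyl boronate, which should give the E-alkenyl boronate under thermodynamic control; the remote (R) centre is untouched.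

Step 15
Reactants: 23 bromoenone ester; 29 (R,E)-alkenyl boronate
Product: 30 tert-butyl (E)-4-[(1R,5R,6S)-3-[(R,E)-6-{[tert-butyldimethylsilyl]oxy}hept-1-en-1-yl]-4-{[(tert-butyldimethylsilyl)oxy]methyl}-5-hydroxy-2-oxo-6-[(S)-1-(2,4,6-triisopropylphenyl)ethoxy]cyclohex-3-en-1-yl]-2-methylbut-2-enoate
Conditions: PdCl2(dppf) (10 mol %), K3PO4, THF/H2O (10:1), rt
Reagents that add atoms: none
Why: Suzuki–Miyaura coupling: oxidative addition of the α-bromoenone to zerovalent palladium is fast and transmetalation of the E-alkenyl boronate proceeds with retention of geometry, while room temperature and phosphate base should spare the β-alkoxy ketone and the C1 centre.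

Step 16
Reactants: 30 bis-silyl ether
Product: 31 tert-butyl (E)-4-[(1R,5R,6S)-5-hydroxy-3-[(R,E)-6-hydroxyhept-1-en-1-yl]-4-(hydroxymethyl)-2-oxo-6-[(S)-1-(2,4,6-triisopropylphenyl)ethoxy]cyclohex-3-en-1-yl]-2-methylbut-2-enoate
Conditions: HF·pyridine, THF/pyridine, 0 °C to rt
Reagents that add atoms: none
Why: Fluoride cleavage of both silyl ethers in a pyridine-buffered medium that should leave the tert-butyl ester, the benzylic ether and the β-alkoxy ketone intact.

Step 17
Reactants: 31 triol ester
Product: 32 Pestallic acid I, (E)-4-[(1R,5R,6S)-5,6-dihydroxy-3-[(R,E)-6-hydroxyhept-1-en-1-yl]-4-(hydroxymethyl)-2-oxocyclohex-3-en-1-yl]-2-methylbut-2-enoic acid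
Conditions: TFA/CH2Cl2/H2O (20:75:5), 0 °C; then aq. NaHCO3/MeOH and acidification to pH 4
Reagents that add atoms: none
Why: Acidolysis: the tert-butyl ester loses 2-methylpropene and the benzylic ether ionises to the 1-arylethyl cation, which water traps, so the C6–O bond is never broken and no stereocentre is touched; hydroxylated cyclohexenones of this kind are expected to tolerate cold aqueous trifluoroacetic acid.

**Compound list**

1 | 1,3-dihydroxyacetone (commercial as the dimer) | OCC(=O)CO | starting material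
2 | ethyl (triphenylphosphoranylidene)acetate | CCOC(=O)C=P(c1ccccc1)(c1ccccc1)c1ccccc1 | starting material
3 | ethyl 4-hydroxy-3-(hydroxymethyl)but-2-enoate | CCOC(=O)C=C(CO)CO | intermediate
4 | 4-(hydroxymethyl)furan-2(5H)-one | O=C1C=C(CO)CO1 | intermediate
5 | 4-{[(tert-butyldimethylsilyl)oxy]methyl}furan-2(5H)-one | O=C1C=C(CO[Si](C)(C)C(C)(C)C)CO1 | intermediate
6 | 3,4-dibromo-4-{[(tert-butyldimethylsilyl)oxy]methyl}dihydrofuran-2(3H)-one | O=C1OCC(Br)(CO[Si](C)(C)C(C)(C)C)C1Br | intermediate
7 | 3-bromo-4-{[(tert-butyldimethylsilyl)oxy]methyl}furan-2(5H)-one | O=C1OCC(CO[Si](C)(C)C(C)(C)C)=C1Br | intermediate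
8 | (S)-1-(2,4,6-triisopropylphenyl)ethanol | C[C@H](O)c1c(C(C)C)cc(C(C)C)cc1C(C)C | starting material
9 | (S)-2-[1-(allyloxy)ethyl]-1,3,5-triisopropylbenzene | C[C@H](OCC=C)c1c(C(C)C)cc(C(C)C)cc1C(C)C | intermediate
10 | acrylic acid | C=CC(=O)O | starting material
11 | (E)-4-[(S)-1-(2,4,6-triisopropylphenyl)ethoxy]but-2-enoic acid | C[C@H](OC/C=C/C(=O)O)c1c(C(C)C)cc(C(C)C)cc1C(C)C | intermediate
12 | dilithium (Z)-dienediolate of 11 | C[C@H](O/C=C\C=C([O-])[O-])c1c(C(C)C)cc(C(C)C)cc1C(C)C.[Li+].[Li+] | intermediate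
13 | (Z)-4-[(S)-1-(2,4,6-triisopropylphenyl)ethoxy]but-3-enoic acid | C[C@H](O/C=C\CC(=O)O)c1c(C(C)C)cc(C(C)C)cc1C(C)C | intermediate
14 | (Z)-4-[(S)-1-(2,4,6-triisopropylphenyl)ethoxy]but-3-enoyl chloride | C[C@H](O/C=C\CC(=O)Cl)c1c(C(C)C)cc(C(C)C)cc1C(C)C | intermediate
15 | 3-bromo-4-{[(tert-butyldimethylsilyl)oxy]methyl}furan-2-yl (Z)-4-[(S)-1-(2,4,6-triisopropylphenyl)ethoxy]but-3-enoate | C[C@H](O/C=C\CC(=O)Oc1occ(CO[Si](C)(C)C(C)(C)C)c1Br)c2c(C(C)C)cc(C(C)C)cc2C(C)C | intermediate
16 | exo cycloadduct (oxanorbornene fused γ-lactone; lactone CH2 and auxiliary ether syn to the oxygen bridge) | O=C1C[C@@H]2[C@H](O[C@@H](C)c4c(C(C)C)cc(C(C)C)cc4C(C)C)[C@@H]3O[C@@]2(O1)C(Br)=C3CO[Si](C)(C)C(C)(C)C | intermediate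
17 | lactol of 16 (anomeric mixture) | OC1C[C@@H]2[C@H](O[C@@H](C)c4c(C(C)C)cc(C(C)C)cc4C(C)C)[C@@H]3O[C@@]2(O1)C(Br)=C3CO[Si](C)(C)C(C)(C)C | intermediate
18 | tert-butyl 2-bromopropanoate | CC(Br)C(=O)OC(C)(C)C | starting material
19 | triphenylphosphine | c1ccc(cc1)P(c1ccccc1)c1ccccc1 | starting material
20 | (1-tert-butoxy-1-oxopropan-2-yl)triphenylphosphonium bromide | CC(C(=O)OC(C)(C)C)[P+](c1ccccc1)(c1ccccc1)c1ccccc1.[Br-] | intermediate
21 | tert-butyl 2-(triphenylphosphoranylidene)propanoate | CC(=P(c1ccccc1)(c1ccccc1)c1ccccc1)C(=O)OC(C)(C)C | intermediate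
22 | 2-[(1R,5R,6S)-3-bromo-4-{[(tert-butyldimethylsilyl)oxy]methyl}-5-hydroxy-2-oxo-6-[(S)-1-(2,4,6-triisopropylphenyl)ethoxy]cyclohex-3-en-1-yl]acetaldehyde | O=CC[C@H]1C(=O)C(Br)=C(CO[Si](C)(C)C(C)(C)C)[C@@H](O)[C@H]1O[C@@H](C)c2c(C(C)C)cc(C(C)C)cc2C(C)C | intermediate
23 | tert-butyl (E)-4-[(1R,5R,6S)-3-bromo-4-{[(tert-butyldimethylsilyl)oxy]methyl}-5-hydroxy-2-oxo-6-[(S)-1-(2,4,6-triisopropylphenyl)ethoxy]cyclohex-3-en-1-yl]-2-methylbut-2-enoate | C/C(=C\C[C@H]1C(=O)C(Br)=C(CO[Si](C)(C)C(C)(C)C)[C@@H](O)[C@H]1O[C@@H](C)c2c(C(C)C)cc(C(C)C)cc2C(C)C)C(=O)OC(C)(C)C | intermediate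
24 | (R)-2-methyloxirane | C[C@@H]1CO1 | starting material
25 | but-3-en-1-ylmagnesium bromide | C=CCC[Mg]Br | starting material
26 | (R)-hept-6-en-2-ol | C[C@@H](O)CCCC=C | intermediate
27 | (R)-tert-butyl(hept-6-en-2-yloxy)dimethylsilane | C[C@@H](O[Si](C)(C)C(C)(C)C)CCCC=C | intermediate
28 | vinylboronic acid pinacol ester | C=CB1OC(C)(C)C(C)(C)O1 | starting material
29 | (R,E)-tert-butyldimethyl{[7-(4,4,5,5-tetramethyl-1,3,2-dioxaborolan-2-yl)hept-6-en-2-yl]oxy}silane | C[C@@H](O[Si](C)(C)C(C)(C)C)CCC/C=C/B1OC(C)(C)C(C)(C)O1 | intermediate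
30 | tert-butyl (E)-4-[(1R,5R,6S)-3-[(R,E)-6-{[tert-butyldimethylsilyl]oxy}hept-1-en-1-yl]-4-{[(tert-butyldimethylsilyl)oxy]methyl}-5-hydroxy-2-oxo-6-[(S)-1-(2,4,6-triisopropylphenyl)ethoxy]cyclohex-3-en-1-yl]-2-methylbut-2-enoate | C/C(=C\C[C@H]1C(=O)C(/C=C/CCC[C@@H](C)O[Si](C)(C)C(C)(C)C)=C(CO[Si](C)(C)C(C)(C)C)[C@@H](O)[C@H]1O[C@@H](C)c2c(C(C)C)cc(C(C)C)cc2C(C)C)C(=O)OC(C)(C)C | intermediate
31 | tert-butyl (E)-4-[(1R,5R,6S)-5-hydroxy-3-[(R,E)-6-hydroxyhept-1-en-1-yl]-4-(hydroxymethyl)-2-oxo-6-[(S)-1-(2,4,6-triisopropylphenyl)ethoxy]cyclohex-3-en-1-yl]-2-methylbut-2-enoate | C/C(=C\C[C@H]1C(=O)C(/C=C/CCC[C@@H](C)O)=C(CO)[C@@H](O)[C@H]1O[C@@H](C)c2c(C(C)C)cc(C(C)C)cc2C(C)C)C(=O)OC(C)(C)C | intermediate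
32 | Pestallic acid I | C/C(=C\C[C@H]1C(=O)C(/C=C/CCC[C@@H](C)O)=C(CO)[C@@H](O)[C@H]1O)C(=O)O | target

**Count and risks**

Total steps: 17. Longest linear sequence: 10 steps (1, 2, 3, 7, 8, 9, 11, 15, 16, 17).

Step 8. The ester tether may fail to reach the cisoid rotamer, so that cycloreversion or thermal decomposition of the furanyl ester outruns cycloaddition. The fallback sets out from 15 and comes back at 17: the tether carbonyl is reduced before the cycloaddition. Reductive acetylation of 15 (i-Bu2AlH, CH2Cl2, −78 °C; then pyridine, DMAP, Ac2O) should give the α-acetoxy ether F1, whose sp3 acetal tether rotates freely and whose 2-alkoxyfuran is the more electron-rich diene. Heating in toluene should then give the cycloadduct acetate F2 with the same exo, all-cis outcome. Methanolysis of the acetate (K2CO3, MeOH, 0 °C) gives lactol 17, so that step 9 is no longer needed.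

Step 9. The aluminium hemiacetal may collapse before the quench, which would set free the aldehyde and the ketone in the presence of hydride and lead to over-reduction. The fallback sets out from 16 and comes back at 22. Mild hydrolysis (aq. NaHCO3, THF) opens the activated lactone to the keto acid F3, in which the hemiketal has already fallen to the C2 ketone and the C5 hydroxyl. BH3·THF at −10 °C should reduce the carboxylic acid faster than the hindered bromoenone and give the primary alcohol F4. An oxidation selective for primary alcohols (TEMPO, PhI(OAc)2, CH2Cl2) gives the hydroxy keto aldehyde 22, which is taken into the Wittig reaction of step 11.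

Step 7. Acylation at carbon (C5 of the butenolide) or base-induced migration of the enol ether double bond into conjugation by way of the ketene may compete with O-acylation. The fallback sets out from 7 and 13 and comes back at 15: silyl transfer replaces the amine base. Compound 7 is converted into the 2-silyloxyfuran F5 (TBSOTf, Et3N, CH2Cl2) and 13 into the acyl fluoride F6 (cyanuric fluoride, pyridine). Fluoride-catalysed O-acylation of the silyl enol ether (catalytic tetrabutylammonium difluorotriphenylsilicate, THF) should then give 15.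

**Further compounds**

F1 | step 8 | 1-acetoxy-1-[(3-bromo-4-{[(tert-butyldimethylsilyl)oxy]methyl}furan-2-yl)oxy]-(Z)-4-[(S)-1-(2,4,6-triisopropylphenyl)ethoxy]but-3-ene (acetal centre unassigned) | C[C@H](O/C=C\CC(OC(C)=O)Oc1occ(CO[Si](C)(C)C(C)(C)C)c1Br)c2c(C(C)C)cc(C(C)C)cc2C(C)C
F2 | step 8 | O-acetate of lactol 17 (exo cycloadduct with acetoxy tetrahydrofuran ring) | CC(=O)OC1C[C@@H]2[C@H](O[C@@H](C)c4c(C(C)C)cc(C(C)C)cc4C(C)C)[C@@H]3O[C@@]2(O1)C(Br)=C3CO[Si](C)(C)C(C)(C)C
F3 | step 9 | 2-[(1R,5R,6S)-3-bromo-4-{[(tert-butyldimethylsilyl)oxy]methyl}-5-hydroxy-2-oxo-6-[(S)-1-(2,4,6-triisopropylphenyl)ethoxy]cyclohex-3-en-1-yl]acetic acid | OC(=O)C[C@H]1C(=O)C(Br)=C(CO[Si](C)(C)C(C)(C)C)[C@@H](O)[C@H]1O[C@@H](C)c2c(C(C)C)cc(C(C)C)cc2C(C)C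
F4 | step 9 | (4R,5S,6R)-2-bromo-3-{[(tert-butyldimethylsilyl)oxy]methyl}-4-hydroxy-6-(2-hydroxyethyl)-5-[(S)-1-(2,4,6-triisopropylphenyl)ethoxy]cyclohex-2-en-1-one | OCC[C@H]1C(=O)C(Br)=C(CO[Si](C)(C)C(C)(C)C)[C@@H](O)[C@H]1O[C@@H](C)c2c(C(C)C)cc(C(C)C)cc2C(C)C
F5 | step 7 | [(3-bromo-4-{[(tert-butyldimethylsilyl)oxy]methyl}furan-2-yl)oxy](tert-butyl)dimethylsilane | CC(C)(C)[Si](C)(C)Oc1occ(CO[Si](C)(C)C(C)(C)C)c1Br
F6 | step 7 | (Z)-4-[(S)-1-(2,4,6-triisopropylphenyl)ethoxy]but-3-enoyl fluoride | C[C@H](O/C=C\CC(=O)F)c1c(C(C)C)cc(C(C)C)cc1C(C)C
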